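One leftover in this flask is free catalyst: if each impurity takes one catalyst, 18 µM charged less 10 µM of impurity leaves 8.00 µM.

common to all: free catalyst 18 µM
- alpha: starting material 0.018 M; impurity 5 µM; run made earlier
- delta: starting material 0.018 M; impurity 7.5 µM; run made earlier
- gamma: starting material 0.0090 M; impurity 10 µM; run made earlier
- flask: starting material 0.018 M; impurity 10 µM; time 15 min

| run | time / min | target / % | isomer of the product / % |
|---|---|---|---|
| alpha | 1.00 | 39 | 46 |
| alpha | 1.50 | 40 | 50 |
| alpha | 2.50 | 42 | 49 |
| alpha | 4.00 | 43 | 51 |
| alpha | 8.00 | 43 | 52 |
| alpha | 12.0 | 42 | 53 |
| delta | 0.833 | 33 | 38 |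
| delta | 2.50 | 40 | 53 |
| delta | 4.00 | 43 | 50 |
| delta | 6.00 | 43 | 52 |
| delta | 10.0 | 42 | 51 |
| delta | 12.0 | 42 | 50 |
| gamma | 2.50 | 44 | 51 |
| gamma | 5.00 | 43 | 54 |
| gamma | 8.00 | 41 | 52 |
| gamma | 10.0 | 42 | 51 |
| gamma | 12.0 | 43 | 52 |

(standard deviation of a reading: 1.5 percentage points)

- ratio of target to isomer of the product at 1.2 s
- ratio of target to isomer of the product at 30 s
- ratio of target to isomer of the product at 15 min

- the numbers in the tables scatter by 1.5 percentage points (one standard deviation)

Two chemists accept that leftover and read the runs on a catalyst clock: a run's time, multiplied by that run's leftover catalyst and divided by this flask's. If the rate goes with free catalyst, this gives the time at which this flask should look the same in percent of the starting material charged. On this clock, delta's first reading falls at 1.09 min, earlier than the first alpha and gamma readings. The ratio read there is 0.868, a reading with its scatter.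

The first chemist holds that target and isomer of the product form side by side at a fixed selectivity, because the ratio shows no trend across the readings. The same ratio then stands at both early times. The second holds that isomer of the product forms from target, so the readings show thermodynamic control and earlier times may show kinetic control, with the ratio starting high. On the clock, 1.09 min is 2.18 times 30 s and 54.5 times 1.2 s, so both early times stand before the first reading.

The forecast sides with the first: 0.83 at 1.2 s (range 0.4 to 1.5), 0.83 at 30 s and 0.83 at 15 min, with the earliest value “really unobserved, so its range is wide”.

The flask gives 3.74, 0.888 and 0.833.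

    target + free catalyst ⇌ isomer of the product + free catalyst, rate k1*[free catalyst]*[target] forward; the back reaction follows from the equilibrium constant (K = 1.20, k = 58000 /M/s)
    free catalyst + impurity → spent catalyst (k = 1.90 × 10⁶ /M/s)
    starting material + free catalyst ⇌ target + free catalyst, rate k3*[starting material]*[free catalyst] forward; the back reaction follows from the equilibrium constant (K = 8.00, k = 2500 /M/s)

The value at 1.2 s stands above the forecast's high end, and the second view holds. In this flask target equals isomer of the product at 0.209 min. By 0.450 min the ratio in this flask is 0.896, close to the late 0.833, so the first view's constant ratio is a fair description from about that time on, which is earlier than 1.09 min.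

Now take the neighbour flask charged with 1.7 × 10⁻⁵ M of impurity. Its leftover is 1.00 µM, so its 15 min stands at 1.88 min on this flask's clock, later than 1.09 min. The clock therefore expects the late ratio, with starting material somewhat below this flask's 19.5% at 1.50 min. The neighbour computes to a ratio of 0.838 with 14.2% of starting material.

(The earlier runs and the new flask were generated by integration for substances that don't exist; the scatter is artificial.)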